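**Retrosynthetic overview**

1. The target comes from epoxy alcohol 33 by acetylation of O8. The cis C4–C5 epoxide is formed last, by SN2 closure of O5 onto a C4 mesylate (inversion) when fluoride cuts a temporary O5–Si(i-Pr)2–O8 tether.
2. The ten-membered carbocycle is closed at C3–C4 by an intramolecular Nozaki–Hiyama–Kishi addition of the Z-alkenyl iodide C2=C3–I to the C4 aldehyde of 30 (third ring formed).
3. What makes this possible: C4 is an oxygen-bearing carbon bonded directly to the Z-alkene terminus C3 (an alkenyl–carbinol bond inside the unit O1–C1–C2=C3–C4–O). Both chain ends hang on pre-formed rings: the trans-α-methylene-γ-lactone (O1, C1, C10, C11, C12) and a temporary seven-membered 1,3,2-dioxasilepine (O5, C5, C6=C7, C8, O8, Si) that holds C5 and C8 cis on the enoate.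
4. C9–C10 comes from a Hosomi–Sakurai addition of butenolide allylsilane 21 (lactone ring by metathesis, C1 by kinetic resolution) to silepine aldehyde 13. This sets C9 and C10 and unveils the methylene lactone; O9 is then acylated with (2S,3S)-epoxyangelic acid 26.
5. Silepine 13 (temporary ring) comes from a silicon-tethered ring-closing metathesis of two chiral-pool allylic alcohols (3 from (S)-glycidol, 9 from methyl (S)-glycerate acetonide). This fixes C5, C8 and the C6=C7 geometry.

Key step: step 22

Remark: locants used throughout are C1 (lactone O–CH), C2=C3 (Z), C4/C5 (epoxide carbons), C6=C7 (C7 bears CO2Me), C8 (OAc), C9 (O-acyl), C10 (ring fusion CH), C11(=C13H2)–C12(=O) (lactone). H2IMes is 1,3-dimesityl-4,5-dihydroimidazol-2-ylidene. The ligand in step 22 is N-{2-[4-(propan-2-yl)-4,5-dihydro-1,3-oxazol-2-yl]-6-methylphenyl}methanesulfonamide, and it is assumed that the antipode directing Re-face addition (both are made from L- or D-valinol) has to be identified by trial.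

**Route**

Step 1
Reactants: 1 (S)-glycidol
Product: 2 (2R)-2-{[(4-methoxyphenyl)methoxy]methyl}oxirane
Conditions: NaH, 4-methoxybenzyl chloride, Bu4NI (cat.), THF/DMF, 0 °C to rt
Reagents that add atoms: 4-methoxybenzyl chloride, COc1ccc(CCl)cc1
Why: Williamson etherification of the primary alkoxide leaves the epoxide carbon (future C5) untouched, a Payne shift of glycidol being degenerate.

Step 2
Reactants: 2 (2R)-2-{[(4-methoxyphenyl)methoxy]methyl}oxirane
Product: 3 (2R)-1-[(4-methoxyphenyl)methoxy]but-3-en-2-ol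
Conditions: Me3S+ I− (3 equiv), n-BuLi (2.9 equiv), THF, −10 °C to rt
Reagents that add atoms: trimethylsulfonium iodide, C[S+](C)C.[I-]
Why: Dimethylsulfonium methylide opens the terminal epoxide at CH2 and the β-oxido sulfonium salt loses Me2S, a known one-carbon epoxide-to-allylic-alcohol homologation that does not touch the carbinol stereocenter.

Step 3
Reactants: 4 methyl (4S)-2,2-dimethyl-1,3-dioxolane-4-carboxylate
Product: 6 (4R)-4-ethynyl-2,2-dimethyl-1,3-dioxolane, via aldehyde 5 (not isolated)
Conditions: i-Bu2AlH, CH2Cl2, −78 °C; then MeOH, K2CO3, dimethyl (1-diazo-2-oxopropyl)phosphonate, 0 °C to rt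
Reagents that add atoms: dimethyl (1-diazo-2-oxopropyl)phosphonate, COP(=O)(OC)C(=[N+]=[N-])C(C)=O
Why: Partial ester reduction followed in the same flask by Seyferth–Gilbert homologation with the Ohira–Bestmann reagent turns the ester carbon into the alkyne carbon (future C7) without isolating the epimerisable α-alkoxy aldehyde.

Step 4
Reactants: 6 (4R)-4-ethynyl-2,2-dimethyl-1,3-dioxolane
Product: 7 methyl 2-[(4R)-2,2-dimethyl-1,3-dioxolan-4-yl]prop-2-enoate
Conditions: Pd(OAc)2 (1 mol %), 2-(diphenylphosphino)pyridine (20 mol %), CH3SO3H (5 mol %), CO (10 bar), MeOH, 45 °C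
Reagents that add atoms: carbon monoxide, [C-]#[O+]; methanol, CO
Why: Palladium/pyridylphosphine-catalysed hydromethoxycarbonylation of a terminal alkyne adds H and CO2Me in the Markovnikov sense and should give the 2-substituted acrylate (future C6=C7 with its ester) without touching the stereocenter.

Step 5
Reactants: 7 methyl 2-[(4R)-2,2-dimethyl-1,3-dioxolan-4-yl]prop-2-enoate
Product: 8 methyl (3R)-3,4-dihydroxy-2-methylidenebutanoate
Conditions: AcOH/H2O 4:1, 30 °C, then azeotropic removal of acid below 30 °C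
Reagents that add atoms: none
Why: Mild acid hydrolysis of the terminal isopropylidene acetal frees the diol, the temperature being kept low so that the γ-hydroxy ester does not lactonise.

Step 6
Reactants: 8 methyl (3R)-3,4-dihydroxy-2-methylidenebutanoate
Product: 9 methyl (3R)-3-hydroxy-2-methylidene-4-[(triethylsilyl)oxy]butanoate
Conditions: Et3SiCl (1.05 equiv), imidazole, CH2Cl2, −40 °C
Reagents that add atoms: chlorotriethylsilane, CC[Si](Cl)(CC)CC
Why: The primary hydroxyl is silylated much faster than the hindered secondary allylic one, which leaves the C8 hydroxyl free for the tether.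

Step 7
Reactants: 3 (2R)-1-[(4-methoxyphenyl)methoxy]but-3-en-2-ol; 9 methyl (3R)-3-hydroxy-2-methylidene-4-[(triethylsilyl)oxy]butanoate
Product: 11 mixed di(propan-2-yl)silyl ketal of 3 and 9, via chlorosilane 10 (not isolated)
Conditions: 3, i-Pr2SiCl2 (3 equiv), imidazole, CH2Cl2, 0 °C, excess silane removed in vacuo; then 9, imidazole, DMF, rt
Reagents that add atoms: dichlorodi(propan-2-yl)silane, CC(C)[Si](Cl)(Cl)C(C)C
Why: Stepwise silylation (alkoxychlorosilane from the first alcohol with excess dichlorosilane, then capture by the second alcohol) is the standard way to a mixed bis(alkoxy)silane, here the temporary tether between O5 and O8.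

Step 8
Reactants: 11 mixed di(propan-2-yl)silyl ketal
Product: 12 methyl (4R,7R)-4-{[(4-methoxyphenyl)methoxy]methyl}-2,2-di(propan-2-yl)-7-{[(triethylsilyl)oxy]methyl}-4,7-dihydro-1,3,2-dioxasilepine-6-carboxylate
Conditions: second-generation Hoveyda–Grubbs catalyst RuCl2(H2IMes)(=CH-C6H4-2-O-i-Pr) (10 mol %), toluene (5 mM), 90 °C, argon sparge
Reagents that add atoms: none
Why: Silicon-tethered ring-closing metathesis between the vinyl group and the acrylate methylene should close the seven-membered ring, in which the trisubstituted C6=C7 bond can only have C5 and C8 cis (the geometry of the target), with loss of ethene.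

Step 9
Reactants: 12 silepine triethylsilyl ether
Product: 13 methyl (4R,7R)-7-formyl-4-{[(4-methoxyphenyl)methoxy]methyl}-2,2-di(propan-2-yl)-4,7-dihydro-1,3,2-dioxasilepine-6-carboxylate
Conditions: (COCl)2, DMSO, CH2Cl2, −78 to −40 °C; then Et3N, −78 to −30 °C; used crude
Reagents that add atoms: none
Why: Primary triethylsilyl ethers are cleaved and oxidised directly under Swern conditions while the secondary cyclic silyl ketal should survive, so the C9 aldehyde is unmasked in one step and used at once to avoid epimerisation at C8.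

Step 10
Reactants: 14 ethyl (2Z)-3-iodoprop-2-enoate
Product: 16 racemic (1Z)-1-iodopenta-1,4-dien-3-ol, via iodoacrolein 15 (not isolated)
Conditions: i-Bu2AlH, CH2Cl2, −78 °C; then CH2=CHMgBr, THF, −78 to −40 °C
Reagents that add atoms: vinylmagnesium bromide, C=C[Mg]Br
Why: Reduction to (Z)-3-iodoacrolein at −78 °C and immediate 1,2-addition of the vinyl Grignard reagent in the same flask avoids Z-to-E isomerisation of the aldehyde and gives the racemic bis-allylic alcohol.

Step 11
Reactants: 16 racemic (1Z)-1-iodopenta-1,4-dien-3-ol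
Product: 17 (3S,1Z)-1-iodopenta-1,4-dien-3-ol
Conditions: Ti(O-i-Pr)4 (0.15 equiv), L-(+)-diisopropyl tartrate (0.2 equiv), t-BuOOH (0.6 equiv), 4 Å sieves, CH2Cl2, −20 °C
Reagents that add atoms: none
Why: Sharpless kinetic resolution, in which L-(+)-tartrate epoxidises the (R)-enantiomer at its vinyl group (the electron-poor Z-iodoalkene does not react), so that the (S)-alcohol, the future C1, is recovered.

Step 12
Reactants: 18 ethyl 2-[(trimethylsilyl)methyl]prop-2-enoate
Product: 19 2-[(trimethylsilyl)methyl]prop-2-enoic acid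
Conditions: LiOH, THF/H2O, rt; then 1 M HCl to pH 3
Reagents that add atoms: lithium hydroxide, [Li+].[OH-]
Why: Plain saponification of the ethyl ester, to which the allylsilane is inert.

Step 13
Reactants: 17 (3S,1Z)-1-iodopenta-1,4-dien-3-ol; 19 2-[(trimethylsilyl)methyl]prop-2-enoic acid
Product: 20 (3S,1Z)-1-iodopenta-1,4-dien-3-yl 2-[(trimethylsilyl)methyl]prop-2-enoate
Conditions: DCC, DMAP (cat.), CH2Cl2, 0 °C
Reagents that add atoms: none
Why: Steglich esterification acylates the secondary alcohol with retention at C1.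

Step 14
Reactants: 20 dienyl acrylate
Product: 21 (5S)-5-[(Z)-2-iodoethenyl]-3-[(trimethylsilyl)methyl]furan-2(5H)-one
Conditions: second-generation Grubbs catalyst RuCl2(H2IMes)(PCy3)(=CHPh) (5 mol %), toluene (10 mM), 80 °C
Reagents that add atoms: none
Why: Ring-closing metathesis between the terminal vinyl group and the 2-substituted acrylate should close the butenolide under neutral conditions (no epimerisation of the acidic C1–H), the iodoalkene being a spectator.

Step 15
Reactants: 13 silepine aldehyde; 21 butenolide allylsilane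
Product: 22 C9 alcohol with the α-methylene-γ-lactone (C1 S, C9 S, C10 R; silepine 4R,7R)
Conditions: BF3·OEt2 (2 equiv), 21 (1.5 equiv), CH2Cl2, −78 to −40 °C
Reagents that add atoms: none
Why: Hosomi–Sakurai (SE2′) addition through an open antiperiplanar transition state, in which the aldehyde should reach C10 on the butenolide face opposite the C1 iodoethenyl group (C9 trans to C2), keep its chain away from C1 (O9 and C1 syn along C8–C11) and be attacked anti to the C8–O bond (Felkin–Anh, 8,9-anti), all three elements being matched, while loss of silicon gives the exocyclic methylene lactone.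

Step 16
Reactants: 23 methyl (2Z)-2-methylbut-2-enoate (methyl angelate)
Product: 24 (2Z)-2-methylbut-2-en-1-ol
Conditions: i-Bu2AlH (2.2 equiv), CH2Cl2, −78 °C
Reagents that add atoms: none
Why: 1,2-Reduction of the ester at low temperature keeps the Z-trisubstituted alkene from isomerising to the tiglate series.

Step 17
Reactants: 24 (2Z)-2-methylbut-2-en-1-ol
Product: 25 [(2R,3S)-2,3-dimethyloxiran-2-yl]methanol
Conditions: Ti(O-i-Pr)4 (0.1 equiv), D-(−)-diisopropyl tartrate (0.12 equiv), t-BuOOH (2 equiv), 4 Å sieves, CH2Cl2, −20 °C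
Reagents that add atoms: tert-butyl hydroperoxide, CC(C)(C)OO
Why: Sharpless asymmetric epoxidation of the Z-allylic alcohol, in which D-(−)-tartrate delivers oxygen to the face that gives the (2R,3S)-epoxy alcohol, the cis relation of CH2OH and the C3 methyl coming from the Z-alkene.

Step 18
Reactants: 25 [(2R,3S)-2,3-dimethyloxiran-2-yl]methanol
Product: 26 (2S,3S)-2,3-dimethyloxirane-2-carboxylic acid
Conditions: TEMPO (0.2 equiv), PhI(OAc)2 (2.2 equiv), MeCN/H2O 1:1, rt
Reagents that add atoms: water, O
Why: Nitroxyl-catalysed oxidation of the primary alcohol through the aldehyde hydrate to the acid leaves the epoxide intact, the C2 descriptor changing to S by priority only.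

Step 19
Reactants: 22 C9 alcohol; 26 (2S,3S)-2,3-dimethyloxirane-2-carboxylic acid
Product: 28 C9 epoxyangelate ester, via mixed anhydride 27 (not isolated)
Conditions: 26, 2,4,6-trichlorobenzoyl chloride, Et3N, THF, rt; then 22, DMAP, toluene, rt
Reagents that add atoms: none
Why: Yamaguchi esterification through the mixed anhydride should acylate the hindered C9 hydroxyl with the α-quaternary acid while O8 is still locked in the silyl ketal, so that no acyl migration between O8 and O9 can occur.

Step 20
Reactants: 28 C9 epoxyangelate ester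
Product: 29 primary C4 alcohol
Conditions: DDQ (1.5 equiv), CH2Cl2/pH 7 buffer 10:1, 0 °C
Reagents that add atoms: none
Why: Oxidative cleavage of the 4-methoxybenzyl ether under buffered, neutral conditions that spare the silyl ketal, the alkenyl iodide, the epoxy ester and the methylene lactone.

Step 21
Reactants: 29 primary C4 alcohol
Product: 30 C4 aldehyde with the Z-alkenyl iodide (C1 S, C5 R, C8 R, C9 S, C10 S)
Conditions: Dess–Martin periodinane, NaHCO3, CH2Cl2, 0 °C; used at once
Reagents that add atoms: none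
Why: Buffered Dess–Martin oxidation gives the α-silyloxy aldehyde without base, which matters because C5–H is α to the aldehyde and vinylogously activated by the enoate.

Step 22
Reactants: 30 C4 aldehyde with the Z-alkenyl iodide
Product: 31 ring-closed C4 allylic alcohol (1R,4R,5R,8R,9S,10S)
Conditions: CrCl2 (8 equiv), oxazoline–sulfonamide ligand (8.8 equiv), Et3N (8.8 equiv), THF, rt; NiCl2 (0.2 equiv); syringe-pump addition of 30 to 2 mM, rt
Reagents that add atoms: none
Why: Nozaki–Hiyama–Kishi reaction, in which zerovalent nickel (made from NiCl2 by divalent chromium) inserts into the C3–I bond, the alkenyl group passes to trivalent chromium with retention of the Z geometry, and the alkenylchromium adds to the C4 aldehyde to give the chromium alkoxide of 31. The closest known reaction type is the Ni/Cr-mediated cyclisation of alkenyl iodide–aldehydes to medium and large rings, including the variant with chiral oxazoline–sulfonamide ligands on chromium. The ten-membered carbocycle closes in a 10-exo-trig mode and is the third ring, fused to the lactone at C1–C10 and to the silepine along C5–C8. The one new stereocenter, C4, is set under reagent control, because the ligand-bound chromium must deliver C3 to the Re face of the aldehyde to give the 4R alcohol (4,5-syn, O4 trans to O5 on the new ring), which is opposite to the Felkin–Anh preference of the α-silyloxy aldehyde. The step needs chemoselectivity (only the C–I bond is activated, and the esters, enoates, epoxy ester and silyl ketal should be inert to CrCl2), retention of the Z-alkene, and cyclisation over oligomerisation. Cyclisation is secured by high dilution and by the two existing rings, which fix C2 and C9 trans on the lactone and hold C5 and C8 cis on the C6=C7 bond, so that only the C1–C2, C4–C5, C8–C9 and C9–C10 bonds must rotate into place.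

Step 23
Reactants: 31 ring-closed C4 allylic alcohol
Product: 33 epoxy alcohol with free C8–OH (1R,4S,5R,8R,9S,10S), via mesylate 32 (not isolated)
Conditions: (CH3SO2)2O, Et3N, CH2Cl2, −30 °C; then Bu4NF (3 equiv), THF, −30 to 0 °C
Reagents that add atoms: none
Why: Sulfonylation of the C4 hydroxyl with retention, after which fluoride cleaves the silicon tether and the freed O5 alkoxide should displace the allylic mesylate in a 3-exo-tet SN2 reaction with inversion at C4 to give the cis-epoxide (4S,5R), O8 being released in the same operation.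

Step 24
Reactants: 33 epoxy alcohol with free C8–OH
Product: 34 target CNP0077533.1
Conditions: Ac2O, pyridine, DMAP (cat.), CH2Cl2, 0 °C
Reagents that add atoms: acetic anhydride, CC(=O)OC(C)=O
Why: Standard acetylation of the one remaining secondary hydroxyl at C8 completes the target.

**Compound list**

1 | (S)-glycidol, [(2S)-oxiran-2-yl]methanol | C1O[C@H]1CO | starting material
2 | (2R)-2-{[(4-methoxyphenyl)methoxy]methyl}oxirane | C1O[C@H]1COCc2ccc(OC)cc2 | intermediate
3 | (2R)-1-[(4-methoxyphenyl)methoxy]but-3-en-2-ol | C=C[C@@H](O)COCc1ccc(OC)cc1 | intermediate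
4 | methyl (4S)-2,2-dimethyl-1,3-dioxolane-4-carboxylate | COC(=O)[C@@H]1COC(C)(C)O1 | starting material
5 | (4S)-2,2-dimethyl-1,3-dioxolane-4-carbaldehyde | O=C[C@@H]1COC(C)(C)O1 | intermediate
6 | (4R)-4-ethynyl-2,2-dimethyl-1,3-dioxolane | C#C[C@@H]1COC(C)(C)O1 | intermediate
7 | methyl 2-[(4R)-2,2-dimethyl-1,3-dioxolan-4-yl]prop-2-enoate | C=C(C(=O)OC)[C@@H]1COC(C)(C)O1 | intermediate
8 | methyl (3R)-3,4-dihydroxy-2-methylidenebutanoate | C=C(C(=O)OC)[C@@H](O)CO | intermediate
9 | methyl (3R)-3-hydroxy-2-methylidene-4-[(triethylsilyl)oxy]butanoate | C=C(C(=O)OC)[C@@H](O)CO[Si](CC)(CC)CC | intermediate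
10 | chloro{[(2R)-1-[(4-methoxyphenyl)methoxy]but-3-en-2-yl]oxy}di(propan-2-yl)silane | C=C[C@H](COCc1ccc(OC)cc1)O[Si](Cl)(C(C)C)C(C)C | intermediate
11 | methyl (3R)-3-[({[(2R)-1-[(4-methoxyphenyl)methoxy]but-3-en-2-yl]oxy}di(propan-2-yl)silyl)oxy]-2-methylidene-4-[(triethylsilyl)oxy]butanoate | C=C[C@H](COCc1ccc(OC)cc1)O[Si](C(C)C)(C(C)C)O[C@@H](CO[Si](CC)(CC)CC)C(=C)C(=O)OC | intermediate
12 | methyl (4R,7R)-4-{[(4-methoxyphenyl)methoxy]methyl}-2,2-di(propan-2-yl)-7-{[(triethylsilyl)oxy]methyl}-4,7-dihydro-1,3,2-dioxasilepine-6-carboxylate | CC[Si](CC)(CC)OC[C@@H]1O[Si](C(C)C)(C(C)C)O[C@@H](COCc2ccc(OC)cc2)/C=C1/C(=O)OC | intermediate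
13 | methyl (4R,7R)-7-formyl-4-{[(4-methoxyphenyl)methoxy]methyl}-2,2-di(propan-2-yl)-4,7-dihydro-1,3,2-dioxasilepine-6-carboxylate | O=C[C@@H]1O[Si](C(C)C)(C(C)C)O[C@@H](COCc2ccc(OC)cc2)/C=C1/C(=O)OC | intermediate
14 | ethyl (2Z)-3-iodoprop-2-enoate | CCOC(=O)/C=C\I | starting material
15 | (2Z)-3-iodoprop-2-enal | O=C/C=C\I | intermediate
16 | racemic (1Z)-1-iodopenta-1,4-dien-3-ol | C=CC(O)/C=C\I | intermediate
17 | (3S,1Z)-1-iodopenta-1,4-dien-3-ol | C=C[C@H](O)/C=C\I | intermediate
18 | ethyl 2-[(trimethylsilyl)methyl]prop-2-enoate | CCOC(=O)C(=C)C[Si](C)(C)C | starting material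
19 | 2-[(trimethylsilyl)methyl]prop-2-enoic acid | OC(=O)C(=C)C[Si](C)(C)C | intermediate
20 | (3S,1Z)-1-iodopenta-1,4-dien-3-yl 2-[(trimethylsilyl)methyl]prop-2-enoate | C=C[C@H](OC(=O)C(=C)C[Si](C)(C)C)/C=C\I | intermediate
21 | (5S)-5-[(Z)-2-iodoethenyl]-3-[(trimethylsilyl)methyl]furan-2(5H)-one | C[Si](C)(C)CC1=C[C@@H](/C=C\I)OC1=O | intermediate
22 | methyl (4R,7R)-7-{(S)-hydroxy[(2S,3R)-2-[(Z)-2-iodoethenyl]-4-methylidene-5-oxooxolan-3-yl]methyl}-4-{[(4-methoxyphenyl)methoxy]methyl}-2,2-di(propan-2-yl)-4,7-dihydro-1,3,2-dioxasilepine-6-carboxylate | C=C1C(=O)O[C@H](/C=C\I)[C@H]1[C@H](O)[C@@H]2O[Si](C(C)C)(C(C)C)O[C@@H](COCc3ccc(OC)cc3)/C=C2/C(=O)OC | intermediate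
23 | methyl (2Z)-2-methylbut-2-enoate (methyl angelate) | COC(=O)/C(C)=C\C | starting material
24 | (2Z)-2-methylbut-2-en-1-ol | OC/C(C)=C\C | intermediate
25 | [(2R,3S)-2,3-dimethyloxiran-2-yl]methanol | OC[C@@]1(C)O[C@H]1C | intermediate
26 | (2S,3S)-2,3-dimethyloxirane-2-carboxylic acid | OC(=O)[C@@]1(C)O[C@H]1C | intermediate
27 | (2S,3S)-2,3-dimethyloxirane-2-carboxylic 2,4,6-trichlorobenzoic anhydride | O=C(OC(=O)c1c(Cl)cc(Cl)cc1Cl)[C@@]2(C)O[C@H]2C | intermediate
28 | methyl (4R,7R)-7-[(S)-{[(2S,3S)-2,3-dimethyloxirane-2-carbonyl]oxy}{(2S,3S)-2-[(Z)-2-iodoethenyl]-4-methylidene-5-oxooxolan-3-yl}methyl]-4-{[(4-methoxyphenyl)methoxy]methyl}-2,2-di(propan-2-yl)-4,7-dihydro-1,3,2-dioxasilepine-6-carboxylate | C=C1C(=O)O[C@H](/C=C\I)[C@H]1[C@H](OC(=O)[C@@]2(C)O[C@H]2C)[C@@H]3O[Si](C(C)C)(C(C)C)O[C@@H](COCc4ccc(OC)cc4)/C=C3/C(=O)OC | intermediate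
29 | analogue of 28 with 4-(hydroxymethyl) on the silepine (free C4–OH) | C=C1C(=O)O[C@H](/C=C\I)[C@H]1[C@H](OC(=O)[C@@]2(C)O[C@H]2C)[C@@H]3O[Si](C(C)C)(C(C)C)O[C@@H](CO)/C=C3/C(=O)OC | intermediate
30 | analogue of 28 with 4-formyl on the silepine (C4 aldehyde; C1 S, C5 R, C8 R, C9 S, C10 S) | C=C1C(=O)O[C@H](/C=C\I)[C@H]1[C@H](OC(=O)[C@@]2(C)O[C@H]2C)[C@@H]3O[Si](C(C)C)(C(C)C)O[C@@H](C=O)/C=C3/C(=O)OC | intermediate
31 | ring-closed allylic alcohol: ten-membered carbocycle C1–C10 with Z-C2=C3 and C6=C7(CO2Me) (C5 cis to C8), 4-OH, O5 and O8 bridged by Si(i-Pr)2, 9-O-[(2S,3S)-2,3-dimethyloxirane-2-carbonyl], lactone O1–C12(=O)–C11(=CH2)–C10; (1R,4R,5R,8R,9S,10S) | C=C1C(=O)O[C@@H]2/C=C\[C@@H](O)[C@H](O3)/C=C(/C(=O)OC)[C@@H](O[Si]3(C(C)C)C(C)C)[C@@H](OC(=O)[C@@]4(C)O[C@H]4C)[C@@H]12 | intermediate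
32 | C4 methanesulfonate of 31 (4R) | C=C1C(=O)O[C@@H]2/C=C\[C@@H](OS(C)(=O)=O)[C@H](O3)/C=C(/C(=O)OC)[C@@H](O[Si]3(C(C)C)C(C)C)[C@@H](OC(=O)[C@@]4(C)O[C@H]4C)[C@@H]12 | intermediate
33 | 8-O-deacetyl target: cis-4,5-epoxide, free 8-OH; (1R,4S,5R,8R,9S,10S) | C=C1C(=O)O[C@@H]2/C=C\[C@@H]3O[C@@H]3/C=C(/C(=O)OC)[C@@H](O)[C@@H](OC(=O)[C@@]3(C)O[C@H]3C)[C@@H]12 | intermediate
34 | CNP0077533.1; (1R,4S,5R,8R,9S,10S), acyl group (2S,3S) | C=C1C(=O)O[C@@H]2/C=C\[C@@H]3O[C@@H]3/C=C(/C(=O)OC)[C@@H](OC(C)=O)[C@@H](OC(=O)[C@@]3(C)O[C@H]3C)[C@@H]12 | target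

**Step count and risks**

Total step count: 24. Longest linear sequence: 14 steps (from 4 through steps 3–9, 15 and 19–24).

The three steps most likely to fail:

Step 15. The ester-conjugated allylsilane may be too weak a nucleophile, so that protodesilylation or Lewis-acid-induced epimerisation of the aldehyde outruns C–C bond formation, or the open transition state may lose its syn preference. The fallback sets out from 17 (and uses 13 as before). Alcohol 17 is esterified with commercial 2-(bromomethyl)prop-2-enoic acid (DCC) to the bromomethyl acrylate ester F1. Ring-closing metathesis then gives the bromomethylbutenolide F2. An indium-mediated Barbier allylation of 13 (indium powder, THF/H2O) through a closed chair transition state is expected to give the C9-epimeric alcohol F3. A Mitsunobu esterification of F3 with acid 26 (PPh3, diisopropyl azodicarboxylate) inverts C9 and comes back to the route at 28.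

Step 22. Facial selectivity at C4 may be poor if the ligand is mismatched with the substrate, and chain growth may compete with ring closure. The fallback sets out from 30. Ligand-free ring closure (CrCl2, NiCl2 cat., DMSO/THF, high dilution) gives 31 together with the C4-epimeric alcohol F4. Dess–Martin oxidation of the mixture converges on the Z-enone F5. Luche reduction (NaBH4, CeCl3·7H2O, MeOH/THF, −78 °C), with hydride adding anti to the C5–O bond (Felkin–Anh, 4,5-syn), comes back at 31.

Step 23. The doubly activated allylic mesylate may ionise or suffer SN2′ attack before the ring closes, and the fluoride medium may induce an acyl shift from O9 to the freed O8. The fallback sets out from 30. Ring closure under the antipodal ligand (or under substrate control as above) gives the C4-epimeric alcohol F4. PPh3/hexachloroacetone (CH2Cl2, −40 °C) converts it with SN2 inversion into the isolable allylic chloride F6. Bu4NF then frees O5, which displaces chloride with a second inversion, and the route is rejoined at 33.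

**Further compounds**

F1 | step 15 | (3S,1Z)-1-iodopenta-1,4-dien-3-yl 2-(bromomethyl)prop-2-enoate | C=C[C@H](OC(=O)C(=C)CBr)/C=C\I
F2 | step 15 | (5S)-3-(bromomethyl)-5-[(Z)-2-iodoethenyl]furan-2(5H)-one | BrCC1=C[C@@H](/C=C\I)OC1=O
F3 | step 15 | C9 epimer of 22 (9R) | C=C1C(=O)O[C@H](/C=C\I)[C@H]1[C@@H](O)[C@@H]2O[Si](C(C)C)(C(C)C)O[C@@H](COCc3ccc(OC)cc3)/C=C2/C(=O)OC
F4 | step 22 | C4 epimer of 31 (4S) | C=C1C(=O)O[C@@H]2/C=C\[C@H](O)[C@H](O3)/C=C(/C(=O)OC)[C@@H](O[Si]3(C(C)C)C(C)C)[C@@H](OC(=O)[C@@]4(C)O[C@H]4C)[C@@H]12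
F5 | step 22 | C4 ketone of 31 (Z-enone) | C=C1C(=O)O[C@@H]2/C=C\C(=O)[C@H](O3)/C=C(/C(=O)OC)[C@@H](O[Si]3(C(C)C)C(C)C)[C@@H](OC(=O)[C@@]4(C)O[C@H]4C)[C@@H]12
F6 | step 23 | C4 chloride (4R) in place of the mesylate of 32 | C=C1C(=O)O[C@@H]2/C=C\[C@@H](Cl)[C@H](O3)/C=C(/C(=O)OC)[C@@H](O[Si]3(C(C)C)C(C)C)[C@@H](OC(=O)[C@@]4(C)O[C@H]4C)[C@@H]12
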